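Late in the run of this flask the question is where it stands, and two chemists dispute that for the flask at 80 min.

- oak: left-handed substrate 0.10 M; right-handed substrate 0.10 M; partner 0.060 M; precatalyst 15 mM; run made earlier
- flask: left-handed substrate 0.10 M; partner 0.120 M; precatalyst 15 mM; right-handed substrate 0.10 M; time 80 min

- oak (time / min: left-handed substrate / %, right-handed substrate / %): 0.667: 49.6, 49.5; 1.00: 49.1, 49.7; 1.33: 49.7, 49.3; 2.50: 48.8, 48.0; 3.00: 48.6, 49.2; 5.00: 48.1, 47.7; 8.00: 45.9, 47.4

(readings scatter by 0.5 percentage points)

- free catalyst is single-handed; left-handed substrate and right-handed substrate are mirror images of each other, charged as a racemate, each of them at the stated concentration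
- an excess is the difference of the two amounts in percent of their sum
- an excess is below zero if the other one leads

- part of the left-handed substrate and right-handed substrate charged together that has reacted at 80 min
- excess of left-handed product over right-handed product in the product at 80 min
- excess of right-handed substrate over left-handed substrate among what is left of the two at 80 min

The first chemist holds that the substrates run on a clock: the fraction left falls by a fixed power of ten in each equal stretch of time. In the oak run at 8.00 min the reading is 45.9% of left-handed and 47.4% of right-handed substrate, together 93.3% of the charge. That is ten to the power −0.0301, a reading with 0.5 percentage points of scatter on each number. The flask runs ten times as long with twice the partner of the oak run. If the rate follows the partner, the power becomes −0.602, so 75.0% of the substrates has reacted.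

The second chemist counts one partner for each product. She divides the partner charge by the two substrate charges together and calls the result the partner ceiling, the fraction of the substrate charge that can become product. It is 60.0% in this flask. The clock's figure is more than that, so she takes partner as the limiting reagent and expects the clock to bend as partner falls.

The forecast takes her side, “it is capped at 60% conversion”, and gives 48% reacted (range 32% to 59%), a product excess of 8% and a substrate excess of 7.3%.

The simulated flask gives 47.0% reacted, a product excess of 80.9% and a substrate excess of 0.00693%.

    partner + catalyst intermediate B → free catalyst + right-handed product (k = 0.120 /M/s)
    2 partner → homo dimer (k = 0.00190 /M/s)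
    left-handed substrate ⇌ right-handed substrate (k = 0.00470 /s)
    partner + precatalyst → free catalyst + spent reagent (k = 0.0160 /M/s)
    partner + catalyst intermediate A → free catalyst + left-handed product (k = 0.280 /M/s)
    free catalyst + left-handed substrate ⇌ catalyst intermediate A (K = 23.0 /M, k = 1.30 /M/s)
    free catalyst + right-handed substrate ⇌ catalyst intermediate B (K = 4.20 /M, k = 6.80 /M/s)

At 80.0 min this flask keeps far less of its partner, 0.032%, than of its right-handed substrate, 53%, and its products together stand at 43.7%, below the ceiling. The clock stands nearer early: at 8.00 min, with 55.0% of the partner still there, it reads 13.0% reacted against 17.4% in the flask, a smaller gap than the one at 80 min. The neighbour charged with 0.048 M of partner has a ceiling of 24.0%, and it reaches 20.3% reacted, with 0.15% of its partner left.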